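**Retrosynthetic overview**
1. Target 32 ⇐ bicyclic alcohol 23 by a late C7 allylic hydroxylation, C2 angeloylation, and C3 oxidation / C2 hydroxylation / axial-selective C3 reduction.
2. Key step: 23 ⇐ epoxy triene 22 in one cationic cascade. Epoxide opening closes ring A (C4–C5), then ring B (C10–C9), then silicon is lost to give the 8(17)-alkene, as in the cyclase route to syn-copalyl diphosphate. The (Z)-type allylsilane gives the 9βH centre through a chair–chair fold; the C20 ester and C13 carbinol are already in place.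
3. 22 ⇐ alkyl iodide 11 + vinyl iodide 19 by B-alkyl Suzuki coupling (C5–C6).
4. 11 ⇐ (R)-linalool (C13) via ozonolysis, vinyl Grignard addition and a Still–Wittig [2,3] shift (C8=C9 geometry).
5. 19 ⇐ propargyl alcohol via anti-carbomagnesiation/iodination (C5=C10 geometry, C20 oxygen), esterification and asymmetric epoxidation (absolute configuration of both rings).

Assumption: the SMILES is taken as drawn, i.e. a 9-epi (syn) labdane with 5α-H, 9β-H (side chain α), 10β-CH2O-acyl, 2α/3α/7α oxygens, 13R and a (2R)-2-methylbutanoate; (R)-2-methylbutanoic acid, tributyl(iodomethyl)stannane, (2-bromoallyl)trimethylsilane and the L-fructose-derived Shi ketone are bought.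

**Route**

Step 1
Reactants: 1 (R)-(−)-linalool
Product: 2 (3R)-3,7-dimethyl-3-(triethylsilyloxy)octa-1,6-diene
Conditions: TESOTf, 2,6-lutidine, CH2Cl2, −78 → 0 °C
Reagents that add atoms: triethylsilyl triflate, CC[Si](CC)(CC)OS(=O)(=O)C(F)(F)F
Why: Silyl triflate/lutidine silylation protects the hindered tertiary allylic alcohol without ionising it, so the C13 stereocentre from the chiral pool is untouched.

Step 2
Reactants: 2 (3R)-3,7-dimethyl-3-(triethylsilyloxy)octa-1,6-diene
Product: 3 (4R)-4-methyl-4-(triethylsilyloxy)hex-5-enal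
Conditions: O3, CH2Cl2/MeOH, pyridine, Sudan Red 7B end-point, −78 °C; then Me2S
Reagents that add atoms: ozone, [O-][O+]=O
Why: Ozonolysis cleaves the electron-rich trisubstituted alkene much faster than the hindered vinyl group next to the silyloxy carbon, giving the aldehyde carbon that becomes C9.

Step 3
Reactants: 3 (4R)-4-methyl-4-(triethylsilyloxy)hex-5-enal; 4 (2-bromoallyl)trimethylsilane
Product: 6 (6R)-6-methyl-6-(triethylsilyloxy)-2-[(trimethylsilyl)methyl]octa-1,7-dien-3-ol (both C3 epimers), via [3-(trimethylsilyl)prop-1-en-2-yl]magnesium bromide 5 (not isolated)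
Conditions: 4, Mg, THF, 40 °C; then 3, −78 → 0 °C; H2O
Reagents that add atoms: none
Why: Grignard 1,2-addition installs C8, C7 and the C17 silane; the new carbinol centre forms as a mixture, which does not matter because it becomes sp2 in step 5.

Step 4
Reactants: 6 (6R)-6-methyl-6-(triethylsilyloxy)-2-[(trimethylsilyl)methyl]octa-1,7-dien-3-ol; 7 tributyl(iodomethyl)stannane
Product: 8 tributyl({[(6R)-6-methyl-6-(triethylsilyloxy)-2-[(trimethylsilyl)methyl]octa-1,7-dien-3-yl]oxy}methyl)stannane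
Conditions: KH, THF, 0 °C; then 7, 0 °C → rt
Reagents that add atoms: none
Why: Williamson etherification of the alkoxide with the reactive α-iodomethylstannane (Still's stannylmethyl ether synthesis), run cold so that alkylation outruns 1,4-silyl migration.

Step 5
Reactants: 8 tributyl(stannylmethyl) ether of 6
Product: 10 (3E,7R)-7-methyl-7-(triethylsilyloxy)-3-[(trimethylsilyl)methyl]nona-3,8-dien-1-ol (CH2CH2OH cis to the C5 chain), via lithiomethyl ether 9 (not isolated)
Conditions: n-BuLi, THF, −78 °C, 30 min; H2O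
Reagents that add atoms: none
Why: Tin–lithium exchange triggers the Still–Wittig [2,3]-sigmatropic rearrangement, whose envelope transition state keeps the carbinol substituent pseudo-axial away from the 2-CH2SiMe3 group and so gives the trisubstituted alkene with the new chain cis to the C11 chain.

Step 6
Reactants: 10 (3E,7R)-7-methyl-7-(triethylsilyloxy)-3-[(trimethylsilyl)methyl]nona-3,8-dien-1-ol
Product: 11 (3R,6E)-9-iodo-3-methyl-3-(triethylsilyloxy)-7-[(trimethylsilyl)methyl]nona-1,6-diene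
Conditions: PPh3, imidazole, I2 (premixed), CH2Cl2, 0 °C
Reagents that add atoms: iodine, II
Why: Appel-type iodination converts the primary alcohol by SN2; the pre-formed phosphonium iodide keeps free iodine away from the allylsilane.

Step 7
Reactants: 12 propargyl alcohol; 13 5-bromo-2-methylpent-2-ene
Product: 16 (2Z)-3-iodo-2-(4-methylpent-3-en-1-yl)prop-2-en-1-ol, via (4-methylpent-3-en-1-yl)magnesium bromide 14 (not isolated), via cyclic alkenylmagnesium alkoxide 15 (not isolated)
Conditions: 13, Mg, Et2O (3 equiv of 14); 12, CuI (10 mol %), Et2O, 0 °C → reflux; then I2, THF, −40 → 0 °C; H2O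
Reagents that add atoms: iodine, II
Why: Cu-catalysed anti-carbomagnesiation of propargyl alcohol (Duboudin reaction) puts the alkyl group on the internal carbon and magnesium in a five-membered chelate cis to CH2O, so iodinolysis with retention fixes the C5=C10 geometry (C20 cis to the future C6).

Step 8
Reactants: 16 (2Z)-3-iodo-2-(4-methylpent-3-en-1-yl)prop-2-en-1-ol; 17 (R)-2-methylbutanoic acid
Product: 18 (2Z)-3-iodo-2-(4-methylpent-3-en-1-yl)prop-2-en-1-yl (2R)-2-methylbutanoate
Conditions: EDC·HCl, DMAP (cat.), CH2Cl2, 0 °C → rt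
Reagents that add atoms: none
Why: Steglich esterification of the unhindered primary allylic alcohol is mild enough not to epimerise the α-stereocentre of the acid.

Step 9
Reactants: 18 (2Z)-3-iodo-2-(4-methylpent-3-en-1-yl)prop-2-en-1-yl (2R)-2-methylbutanoate
Product: 19 (2Z)-2-{2-[(2S)-3,3-dimethyloxiran-2-yl]ethyl}-3-iodoprop-2-en-1-yl (2R)-2-methylbutanoate
Conditions: L-fructose-derived Shi ketone (30 mol %), Oxone, K2CO3, Bu4NHSO4, MeCN/DMM/aq. borate–EDTA buffer (pH 10.5), 0 °C
Reagents that add atoms: potassium peroxymonosulfate (Oxone), [K+].[O-]S(=O)(=O)OO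
Why: Shi asymmetric epoxidation (chiral dioxirane, spiro transition state) selects the electron-rich trisubstituted alkene over the iodo-alkene and, with this catalyst enantiomer, gives the (S)-epoxide that later sets the absolute configuration of both rings.

Step 10
Reactants: 11 (3R,6E)-9-iodo-3-methyl-3-(triethylsilyloxy)-7-[(trimethylsilyl)methyl]nona-1,6-diene; 19 (S)-epoxy vinyl iodide
Product: 22 (2Z,6E,10R)-2-{2-[(2S)-3,3-dimethyloxiran-2-yl]ethyl}-10-methyl-10-(triethylsilyloxy)-6-[(trimethylsilyl)methyl]dodeca-2,6,11-trien-1-yl (2R)-2-methylbutanoate, via alkyllithium 20 (not isolated), via lithium B-alkyl-B-methoxy-9-BBN borate 21 (not isolated)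
Conditions: 11, t-BuLi (2.1 equiv), Et2O, −78 °C; 9-MeO-9-BBN, THF, −78 °C → rt; then 19, Pd(dppf)Cl2 (5 mol %), AsPh3, aq. K3PO4, DMF, rt
Reagents that add atoms: none
Why: B-alkyl Suzuki–Miyaura coupling (Li–I exchange, borate formation, Pd-catalysed sp3–sp2 coupling) joins C6 to C5 with retention of both alkene geometries and tolerates the epoxide, ester and allylsilane.

Step 11
Reactants: 22 epoxy triene
Product: 23 (13R)-3β-hydroxy-13-(triethylsilyloxy)-9βH-labda-8(17),14-dien-20-yl (2R)-2-methylbutanoate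
Conditions: MeAlCl2 (2.5 equiv), CH2Cl2, −94 → −78 °C, 30 min; Et3N/MeOH, then aq. NaHCO3
Reagents that add atoms: none
Why: Epoxide-initiated cation–olefin bicyclization terminated by an allylsilane (SE2′): the (S)-epoxide opens anti at C4 through a chair (3β-OH, 5α-H), anti addition across the C5=C10 alkene gives the trans-decalin with 10β-CH2O-acyl (Stork–Eschenmoser), the C8=C9 geometry (C7 cis to C11) places the side chain axial (9β-H), β-silyl elimination gives only the exocyclic alkene, and excess Lewis acid keeps the ester carbonyl complexed so that it does not capture the C10 cation.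

Step 12
Reactants: 23 bicyclic 3β-alcohol
Product: 24 (13R)-3-oxo-13-(triethylsilyloxy)-9βH-labda-8(17),14-dien-20-yl (2R)-2-methylbutanoate
Conditions: Dess–Martin periodinane, NaHCO3, CH2Cl2, 0 °C → rt
Reagents that add atoms: none
Why: Dess–Martin oxidation of the only free hydroxyl under buffered conditions leaves the tertiary allylic silyl ether, the ester and the alkenes alone.

Step 13
Reactants: 24 3-ketone
Product: 27 (13R)-2α,13-dihydroxy-3-oxo-9βH-labda-8(17),14-dien-20-yl (2R)-2-methylbutanoate, via trimethylsilyl enol ether 25 (not isolated), via silyloxy epoxide 26 (not isolated)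
Conditions: TMSOTf, Et3N, CH2Cl2, 0 °C; then DMDO (1.05 equiv), acetone/CH2Cl2, −78 → −40 °C; then HF·pyridine, pyridine/THF, 0 °C → rt
Reagents that add atoms: dimethyldioxirane, CC1(C)OO1
Why: Rubottom oxidation: enolisation can only go towards C2 (C4 is quaternary), DMDO attacks the electron-rich enol ether from the α-face opposite the axial 4β-methyl and 10β-CH2O-acyl groups, and HF opens the silyloxy epoxide to the equatorial 2α-hydroxy ketone while removing the C13 silyl group.

Step 14
Reactants: 27 2α-hydroxy-3-ketone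
Product: 28 (13R)-2α,3α,13-trihydroxy-9βH-labda-8(17),14-dien-20-yl (2R)-2-methylbutanoate
Conditions: L-Selectride (4 equiv), THF, −78 °C; H2O
Reagents that add atoms: none
Why: Bulky-hydride reduction attacks along the equatorial trajectory from the β-face, as with 2-substituted cyclohexanones, giving the axial 3α-alcohol cis to the 2α-hydroxyl; esters are not reduced at −78 °C.

Step 15
Reactants: 28 2α,3α,13-triol; 29 angelic acid
Product: 31 (13R)-2α-angeloyloxy-3α,13-dihydroxy-9βH-labda-8(17),14-dien-20-yl (2R)-2-methylbutanoate, via angelic 2,4,6-trichlorobenzoic anhydride 30 (not isolated)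
Conditions: 29, 2,4,6-trichlorobenzoyl chloride, Et3N, toluene, rt; then 28, toluene, 75 °C (no DMAP)
Reagents that add atoms: none
Why: Yamaguchi mixed-anhydride esterification acylates only the equatorial secondary 2α-OH (the axial neopentyl 3α-OH and the tertiary 13-OH are inert) and, without DMAP, avoids angelate-to-tiglate isomerisation.

Step 16
Reactants: 31 2α-angelate
Product: 32 (13R)-2α-angeloyloxy-3α,7α,13-trihydroxy-9βH-labda-8(17),14-dien-20-yl (2R)-2-methylbutanoate (target)
Conditions: SeO2 (0.5 equiv), t-BuOOH (2.5 equiv), CH2Cl2, 0 °C → rt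
Reagents that add atoms: selenium dioxide, O=[Se]=O; tert-butyl hydroperoxide, CC(C)(C)OO
Why: SeO2 allylic hydroxylation (ene reaction then [2,3]-sigmatropic shift) attacks the 1,1-disubstituted 8(17)-alkene at its CH2 (C7) rather than its CH (C9) and forms the C–O bond axially on the α-face to give the 7α-alcohol; the electron-poor angelate and the vinyl group (no allylic H) do not react.

**Compound list**
1 | (R)-(−)-linalool | C=C[C@](C)(O)CCC=C(C)C | starting material
2 | (3R)-3,7-dimethyl-3-(triethylsilyloxy)octa-1,6-diene | C=C[C@](C)(O[Si](CC)(CC)CC)CCC=C(C)C | intermediate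
3 | (4R)-4-methyl-4-(triethylsilyloxy)hex-5-enal | C=C[C@](C)(O[Si](CC)(CC)CC)CCC=O | intermediate
4 | (2-bromoallyl)trimethylsilane | C=C(Br)C[Si](C)(C)C | starting material
5 | [3-(trimethylsilyl)prop-1-en-2-yl]magnesium bromide | C=C([Mg]Br)C[Si](C)(C)C | intermediate (not isolated)
6 | (6R)-6-methyl-6-(triethylsilyloxy)-2-[(trimethylsilyl)methyl]octa-1,7-dien-3-ol, both C3 epimers | C=C[C@](C)(O[Si](CC)(CC)CC)CCC(O)C(=C)C[Si](C)(C)C | intermediate
7 | tributyl(iodomethyl)stannane | CCCC[Sn](CCCC)(CCCC)CI | starting material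
8 | tributylstannylmethyl ether of 6 | C=C[C@](C)(O[Si](CC)(CC)CC)CCC(OC[Sn](CCCC)(CCCC)CCCC)C(=C)C[Si](C)(C)C | intermediate
9 | lithiomethyl ether of 6 | C=C[C@](C)(O[Si](CC)(CC)CC)CCC(OC[Li])C(=C)C[Si](C)(C)C | intermediate (not isolated)
10 | (3E,7R)-7-methyl-7-(triethylsilyloxy)-3-[(trimethylsilyl)methyl]nona-3,8-dien-1-ol (CH2CH2OH cis to C5) | C=C[C@](C)(O[Si](CC)(CC)CC)CC/C=C(\CCO)C[Si](C)(C)C | intermediate
11 | (3R,6E)-9-iodo-3-methyl-3-(triethylsilyloxy)-7-[(trimethylsilyl)methyl]nona-1,6-diene | C=C[C@](C)(O[Si](CC)(CC)CC)CC/C=C(\CCI)C[Si](C)(C)C | intermediate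
12 | propargyl alcohol | C#CCO | starting material
13 | 5-bromo-2-methylpent-2-ene | CC(C)=CCCBr | starting material
14 | (4-methylpent-3-en-1-yl)magnesium bromide | CC(C)=CCC[Mg]Br | intermediate (not isolated)
15 | 4-(4-methylpent-3-en-1-yl)-2,5-dihydro-1,2-oxamagnesole (cyclic alkenylmagnesium alkoxide) | CC(C)=CCCC1=C[Mg]OC1 | intermediate (not isolated)
16 | (2Z)-3-iodo-2-(4-methylpent-3-en-1-yl)prop-2-en-1-ol | OC/C(CCC=C(C)C)=C\I | intermediate
17 | (R)-2-methylbutanoic acid | CC[C@@H](C)C(=O)O | starting material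
18 | (2Z)-3-iodo-2-(4-methylpent-3-en-1-yl)prop-2-en-1-yl (2R)-2-methylbutanoate | I/C=C(/CCC=C(C)C)COC(=O)[C@H](C)CC | intermediate
19 | (2Z)-2-{2-[(2S)-3,3-dimethyloxiran-2-yl]ethyl}-3-iodoprop-2-en-1-yl (2R)-2-methylbutanoate | I/C=C(/CC[C@@H]1OC1(C)C)COC(=O)[C@H](C)CC | intermediate
20 | alkyllithium from 11 | C=C[C@](C)(O[Si](CC)(CC)CC)CC/C=C(\CC[Li])C[Si](C)(C)C | intermediate (not isolated)
21 | lithium B-alkyl-B-methoxy-9-BBN borate from 20 | [Li+].C=C[C@](C)(O[Si](CC)(CC)CC)CC/C=C(\CC[B-]1(OC)C2CCCC1CCC2)C[Si](C)(C)C | intermediate (not isolated)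
22 | (2Z,6E,10R)-2-{2-[(2S)-3,3-dimethyloxiran-2-yl]ethyl}-10-methyl-10-(triethylsilyloxy)-6-[(trimethylsilyl)methyl]dodeca-2,6,11-trien-1-yl (2R)-2-methylbutanoate | C=C[C@](C)(O[Si](CC)(CC)CC)CC/C=C(\CC/C=C(/CC[C@@H]1OC1(C)C)COC(=O)[C@H](C)CC)C[Si](C)(C)C | intermediate
23 | (13R)-3β-hydroxy-13-(triethylsilyloxy)-9βH-labda-8(17),14-dien-20-yl (2R)-2-methylbutanoate (5α-H, 9β-H, 10β-CH2O-acyl) | C=C[C@](C)(O[Si](CC)(CC)CC)CC[C@@H]1C(=C)CC[C@H]2C(C)(C)[C@@H](O)CC[C@]12COC(=O)[C@H](C)CC | intermediate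
24 | (13R)-3-oxo-13-(triethylsilyloxy)-9βH-labda-8(17),14-dien-20-yl (2R)-2-methylbutanoate | C=C[C@](C)(O[Si](CC)(CC)CC)CC[C@@H]1C(=C)CC[C@H]2C(C)(C)C(=O)CC[C@]12COC(=O)[C@H](C)CC | intermediate
25 | 3-(trimethylsilyloxy)-2-ene (silyl enol ether of 24) | C=C[C@](C)(O[Si](CC)(CC)CC)CC[C@@H]1C(=C)CC[C@H]2C(C)(C)C(O[Si](C)(C)C)=CC[C@]12COC(=O)[C@H](C)CC | intermediate (not isolated)
26 | 2α,3α-epoxy-3β-(trimethylsilyloxy) derivative of 25 | C=C[C@](C)(O[Si](CC)(CC)CC)CC[C@@H]1C(=C)CC[C@H]2C(C)(C)[C@]3(O[Si](C)(C)C)O[C@@H]3C[C@]12COC(=O)[C@H](C)CC | intermediate (not isolated)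
27 | (13R)-2α,13-dihydroxy-3-oxo-9βH-labda-8(17),14-dien-20-yl (2R)-2-methylbutanoate | C=C[C@](C)(O)CC[C@@H]1C(=C)CC[C@H]2C(C)(C)C(=O)[C@H](O)C[C@]12COC(=O)[C@H](C)CC | intermediate
28 | (13R)-2α,3α,13-trihydroxy-9βH-labda-8(17),14-dien-20-yl (2R)-2-methylbutanoate | C=C[C@](C)(O)CC[C@@H]1C(=C)CC[C@H]2C(C)(C)[C@H](O)[C@H](O)C[C@]12COC(=O)[C@H](C)CC | intermediate
29 | angelic acid, (Z)-2-methylbut-2-enoic acid | C/C=C(/C)C(=O)O | starting material
30 | angelic 2,4,6-trichlorobenzoic anhydride | C/C=C(/C)C(=O)OC(=O)c1c(Cl)cc(Cl)cc1Cl | intermediate (not isolated)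
31 | (13R)-2α-angeloyloxy-3α,13-dihydroxy-9βH-labda-8(17),14-dien-20-yl (2R)-2-methylbutanoate | C=C[C@](C)(O)CC[C@@H]1C(=C)CC[C@H]2C(C)(C)[C@H](O)[C@H](OC(=O)/C(C)=C\C)C[C@]12COC(=O)[C@H](C)CC | intermediate
32 | (13R)-2α-angeloyloxy-3α,7α,13-trihydroxy-9βH-labda-8(17),14-dien-20-yl (2R)-2-methylbutanoate (CNP0391865.1) | C=C[C@](C)(O)CC[C@@H]1C(=C)[C@H](O)C[C@H]2C(C)(C)[C@H](O)[C@H](OC(=O)/C(C)=C\C)C[C@]12COC(=O)[C@H](C)CC | target

**Step count**
Total: 16 steps. Longest linear sequence: 13 steps (steps 1–6 and 10–16); steps 7–9 form the second branch.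

**Three steps most likely to fail**

Step 11 (key cyclization). The ester on the central alkene deactivates it and its carbonyl may capture the C10 cation; the tertiary allylic silyl ether may also ionise. The fallback sets out from 16 and replaces the ester by an ether during the cascade. Alkylation of 16 with NaH and 2-(bromomethyl)naphthalene gives the 2-naphthylmethyl ether F1. Epoxidation under the step 9 conditions gives the (S)-epoxide F2. Coupling with borate 21 as in step 10 gives the ether-protected epoxy triene F3. Cyclization with MeAlCl2 as in step 11 gives the bicyclic naphthylmethyl ether F4. DDQ in CH2Cl2/pH 7 buffer then frees the 3β,20-diol F5. Selective Steglich esterification of its primary C20 hydroxyl with 17 (1.05 equiv, 0 °C) comes back to the route at 23.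

Step 14 (C3 reduction). The hydride must pass the axial 4β-methyl, so the equatorial 3β-alcohol may compete. The fallback sets out from 24 and makes the cis-diol by dihydroxylation instead. KHMDS and PhNTf2 at −78 °C give the enol triflate F6. Pd(OAc)2, PPh3, Bu3N and HCO2H reduce it to the 2-ene F7. OsO4 (1 equiv) in pyridine at −20 °C adds from the open α-face of the ring-A alkene to give the 2α,3α-diol silyl ether F8; the 8(17)-alkene is screened on both faces in this 9-epi series and the vinyl group is deactivated by the neighbouring silyloxy carbon. HF·pyridine then removes the silyl group and comes back to the route at 28.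

Step 16 (C7 hydroxylation). The 7α-hydroxyl ends up 1,3-diaxial to the axial C9 side chain, so the direct hydroxylation may give the 7β-epimer or the enone. The fallback sets out from 31 and sets C7 by reduction instead. SeO2/t-BuOOH at rt followed by MnO2 gathers all C7 products into the 8(17)-en-7-one F9. Luche reduction (NaBH4, CeCl3·7H2O, MeOH, −78 °C) then delivers hydride from the β-face, because the α-face is blocked by the axial side chain, and comes back to the route at 32.

**Further compounds**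
F1 | step 11 | 2-({[(2Z)-3-iodo-2-(4-methylpent-3-en-1-yl)prop-2-en-1-yl]oxy}methyl)naphthalene | I/C=C(/CCC=C(C)C)COCc1ccc2ccccc2c1
F2 | step 11 | 2-({[(2Z)-2-{2-[(2S)-3,3-dimethyloxiran-2-yl]ethyl}-3-iodoprop-2-en-1-yl]oxy}methyl)naphthalene | I/C=C(/CC[C@@H]1OC1(C)C)COCc1ccc2ccccc2c1
F3 | step 11 | 2-naphthylmethyl ether analogue of epoxy triene 22 | C=C[C@](C)(O[Si](CC)(CC)CC)CC/C=C(\CC/C=C(/CC[C@@H]1OC1(C)C)COCc1ccc2ccccc2c1)C[Si](C)(C)C
F4 | step 11 | (13R)-20-(2-naphthylmethoxy)-13-(triethylsilyloxy)-9βH-labda-8(17),14-dien-3β-ol | C=C[C@](C)(O[Si](CC)(CC)CC)CC[C@@H]1C(=C)CC[C@H]2C(C)(C)[C@@H](O)CC[C@]12COCc1ccc2ccccc2c1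
F5 | step 11 | (13R)-13-(triethylsilyloxy)-9βH-labda-8(17),14-diene-3β,20-diol | C=C[C@](C)(O[Si](CC)(CC)CC)CC[C@@H]1C(=C)CC[C@H]2C(C)(C)[C@@H](O)CC[C@]12CO
F6 | step 14 | (13R)-13-(triethylsilyloxy)-3-(trifluoromethylsulfonyloxy)-9βH-labda-2,8(17),14-trien-20-yl (2R)-2-methylbutanoate | C=C[C@](C)(O[Si](CC)(CC)CC)CC[C@@H]1C(=C)CC[C@H]2C(C)(C)C(OS(=O)(=O)C(F)(F)F)=CC[C@]12COC(=O)[C@H](C)CC
F7 | step 14 | (13R)-13-(triethylsilyloxy)-9βH-labda-2,8(17),14-trien-20-yl (2R)-2-methylbutanoate | C=C[C@](C)(O[Si](CC)(CC)CC)CC[C@@H]1C(=C)CC[C@H]2C(C)(C)C=CC[C@]12COC(=O)[C@H](C)CC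
F8 | step 14 | (13R)-2α,3α-dihydroxy-13-(triethylsilyloxy)-9βH-labda-8(17),14-dien-20-yl (2R)-2-methylbutanoate | C=C[C@](C)(O[Si](CC)(CC)CC)CC[C@@H]1C(=C)CC[C@H]2C(C)(C)[C@H](O)[C@H](O)C[C@]12COC(=O)[C@H](C)CC
F9 | step 16 | (13R)-2α-angeloyloxy-3α,13-dihydroxy-7-oxo-9βH-labda-8(17),14-dien-20-yl (2R)-2-methylbutanoate | C=C[C@](C)(O)CC[C@@H]1C(=C)C(=O)C[C@H]2C(C)(C)[C@H](O)[C@H](OC(=O)/C(C)=C\C)C[C@]12COC(=O)[C@H](C)CC
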